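## Retrosynthetic overview

1. Target 27 ⇐ (tert-butyl ester cleavage, O-acetylation, protodesilylation C17–Si → C8=C17 with 9-H, desulfonylation at C6) ⇐ trans-decalin 21, whose ring B holds a C8=C9 allylsilane.
2. 21 ⇐ acyclic triene 20 by one intramolecular Diels–Alder reaction: diene C7=C8–C9=C10, dienophile C5=C6 (E-vinyl sulfone), tether C1–C4. Rings A and B are formed together in this step; no carbocycle of the target exists before it.
3. Enabling feature: ring B (C5–C6–C7–C8–C9–C10) with its exocyclic C8=C17 alkene is a cyclohexene retron once the alkene is drawn as C8=C9 with silicon on C17, and ring A is the four-carbon bridge C1–C4 between the fusion atoms C10 and C5. The quaternary C4 (CH3, CO2R) beside C5 is the only stereocenter of 20; it relays C5 and C10 in the cycloaddition and C9 afterwards.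
4. 20 ⇐ tetrasubstituted (E)-enoate 18 (ester → 2-(silylmethyl)diene) ⇐ B-alkyl Suzuki–Miyaura union of (S)-vinyl sulfone 6 with (E)-enol tosylate 16.
5. 6 ⇐ catalytic asymmetric phase-transfer allylation of tert-butyl 2-cyanopropanoate (sets C4); 16 ⇐ methyl acetoacetate + homoallylic iodide 13 (Zr-catalysed carboalumination of a butynyl silyl ether).

Key step: step 13

Assumption: the (S,S)-ammonium catalyst of step 2 is taken to give (S)-3; should the allylation run with the opposite sense, the (R,R)-catalyst is used and nothing else changes.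
Remark: labdane numbering (C1–C20) is used for positions; 2 and 15 are racemic, and the stereocenter of 15 disappears in step 10.

## Route

Step 1
Reactants: 1 tert-butyl cyanoacetate
Product: 2 tert-butyl 2-cyanopropanoate (racemic)
Conditions: MeI (1.0 equiv), K2CO3, acetone, 0 °C → rt; distillation
Reagents that add atoms: iodomethane, CI
Why: C-methylation of a doubly activated methylene (enolate alkylation, SN2), in which a slight excess of 1 limits dialkylation and the dimethyl by-product is removed by distillation.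

Step 2
Reactants: 2 tert-butyl 2-cyanopropanoate
Product: 3 tert-butyl (S)-2-cyano-2-methylpent-4-enoate
Conditions: allyl bromide, (S,S)-3,4,5-trifluorophenyl-NAS bromide (N-spiro bis-binaphthyl ammonium bromide, 2 mol %), CsOH·H2O, toluene, −40 °C
Reagents that add atoms: allyl bromide, C=CCBr
Why: Asymmetric phase-transfer alkylation, in which the chiral ammonium cation pairs with the cyano ester enolate and shields one enolate face so that SN2 attack on allyl bromide sets the quaternary C4 stereocenter, the bulky tert-butyl ester enlarging the ester/nitrile difference on which the face discrimination rests.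

Step 3
Reactants: 3 tert-butyl (S)-2-cyano-2-methylpent-4-enoate
Product: 5 tert-butyl (S)-2-formyl-2-methylpent-4-enoate, via aluminated aldimine 4 (not isolated)
Conditions: i-Bu2AlH (1.2 equiv), CH2Cl2, −78 °C; then 1 M HCl, 0 °C
Reagents that add atoms: water, O
Why: Partial reduction of the nitrile by hydroalumination stops at the N-aluminated aldimine, which is hydrolysed on work-up, while the neopentyl tert-butyl ester is too hindered to compete at −78 °C and the quaternary center cannot epimerise.

Step 4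
Reactants: 5 tert-butyl (S)-2-formyl-2-methylpent-4-enoate
Product: 6 tert-butyl (S)-2-methyl-2-[(E)-2-(phenylsulfonyl)ethenyl]pent-4-enoate
Conditions: (EtO)2P(O)CH2SO2Ph, NaH, THF, 0 °C → rt
Reagents that add atoms: diethyl [(phenylsulfonyl)methyl]phosphonate, CCOP(=O)(CS(=O)(=O)c1ccccc1)OCC
Why: Horner–Wadsworth–Emmons olefination of a non-enolisable aldehyde with a sulfonyl-stabilised phosphonate anion, which is E-selective and gives a vinyl sulfone that cannot isomerise to the allyl sulfone because C4 is quaternary.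

Step 5
Reactants: 7 tert-butyl(but-3-yn-1-yloxy)dimethylsilane
Product: 10 (E)-5-(tert-butyldimethylsilyloxy)-3-methylpent-2-en-1-ol, via alkenylalane 8 (not isolated), via lithium aluminate 9 (not isolated)
Conditions: Me3Al, Cp2ZrCl2 (0.25 equiv), CH2Cl2, 0 °C → rt; volatiles removed; n-BuLi, THF, −30 °C; (CH2O)n, rt; aqueous potassium sodium tartrate
Reagents that add atoms: trimethylaluminium, C[Al](C)C; formaldehyde (as paraformaldehyde), C=O
Why: Zirconium-catalysed carboalumination adds CH3 and Al syn across the terminal alkyne with methyl on the internal carbon, which fixes the (E)-trisubstituted alkene, and the derived aluminate is hydroxymethylated by formaldehyde with retention.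

Step 6
Reactants: 10 (E)-5-(tert-butyldimethylsilyloxy)-3-methylpent-2-en-1-ol
Product: 11 (E)-5-(tert-butyldimethylsilyloxy)-1-(tert-butyldiphenylsilyloxy)-3-methylpent-2-ene
Conditions: TBDPSCl, imidazole, DMF, rt
Reagents that add atoms: tert-butyl(chloro)diphenylsilane, CC(C)(C)[Si](Cl)(c1ccccc1)c1ccccc1
Why: Silylation of the primary allylic alcohol, chosen because the TBDPS ether outlasts every later step up to step 16.

Step 7
Reactants: 11 (E)-5-(tert-butyldimethylsilyloxy)-1-(tert-butyldiphenylsilyloxy)-3-methylpent-2-ene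
Product: 12 (E)-5-(tert-butyldiphenylsilyloxy)-3-methylpent-3-en-1-ol
Conditions: PPTS (0.2 equiv), MeOH, rt
Reagents that add atoms: none
Why: Acid-catalysed methanolysis cleaves the primary TBS ether far faster than the bulkier TBDPS ether (selective silyl ether solvolysis).

Step 8
Reactants: 12 (E)-5-(tert-butyldiphenylsilyloxy)-3-methylpent-3-en-1-ol
Product: 13 tert-butyl{[(E)-5-iodo-3-methylpent-2-en-1-yl]oxy}diphenylsilane
Conditions: I2, PPh3, imidazole, CH2Cl2, 0 °C → rt
Reagents that add atoms: iodine, II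
Why: Appel-type iodination, SN2 displacement of the alkoxyphosphonium ion by iodide at an unhindered primary carbon.

Step 9
Reactants: 13 tert-butyl{[(E)-5-iodo-3-methylpent-2-en-1-yl]oxy}diphenylsilane; 14 methyl acetoacetate
Product: 15 methyl (E)-2-acetyl-7-(tert-butyldiphenylsilyloxy)-5-methylhept-5-enoate (racemic)
Conditions: NaH, THF/DMF, 0 °C; then 13, 50 °C
Reagents that add atoms: none
Why: Acetoacetic ester alkylation (SN2), in which the weakly basic stabilised enolate favours substitution over E2 of the homoallylic iodide and joins C9 to C11.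

Step 10
Reactants: 15 methyl (E)-2-acetyl-7-(tert-butyldiphenylsilyloxy)-5-methylhept-5-enoate
Product: 16 methyl (E)-2-[(E)-5-(tert-butyldiphenylsilyloxy)-3-methylpent-3-en-1-yl]-3-(tosyloxy)but-2-enoate
Conditions: TsCl, N-methylimidazole, Et3N, toluene, 0 °C → rt
Reagents that add atoms: 4-toluenesulfonyl chloride, Cc1ccc(cc1)S(Cl)(=O)=O
Why: Stereoselective enol tosylation of an α-substituted β-keto ester under non-chelating amine conditions, which places the sulfonate trans to the ester ((E)-isomer) and so fixes CH3 (C20) cis to C8 for the later diene.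

Step 11
Reactants: 6 tert-butyl (S)-2-methyl-2-[(E)-2-(phenylsulfonyl)ethenyl]pent-4-enoate; 16 methyl (E)-2-[(E)-5-(tert-butyldiphenylsilyloxy)-3-methylpent-3-en-1-yl]-3-(tosyloxy)but-2-enoate
Product: 18 1-tert-butyl 8-methyl (S,6E)-7-[(E)-5-(tert-butyldiphenylsilyloxy)-3-methylpent-3-en-1-yl]-2,6-dimethyl-2-[(E)-2-(phenylsulfonyl)ethenyl]oct-6-enedioate, via alkylborane 17 (not isolated)
Conditions: 9-BBN-H, THF, rt; then 16, Pd(OAc)2 (5 mol %), SPhos (10 mol %), 3 M aq. K3PO4, THF, 50 °C
Reagents that add atoms: none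
Why: Anti-Markovnikov hydroboration of the terminal alkene (the electron-poor, hindered vinyl sulfone is left) followed by B-alkyl Suzuki–Miyaura coupling with the activated enol tosylate, which proceeds with retention of alkene geometry and forms the C1–C10 bond with C1 trans to C8.

Step 12
Reactants: 18 1-tert-butyl 8-methyl (S,6E)-7-[(E)-5-(tert-butyldiphenylsilyloxy)-3-methylpent-3-en-1-yl]-2,6-dimethyl-2-[(E)-2-(phenylsulfonyl)ethenyl]oct-6-enedioate
Product: 20 tert-butyl (S,6E)-7-[(E)-5-(tert-butyldiphenylsilyloxy)-3-methylpent-3-en-1-yl]-2,6-dimethyl-2-[(E)-2-(phenylsulfonyl)ethenyl]-8-[(trimethylsilyl)methyl]nona-6,8-dienoate, via bis(silylmethyl) carbinol 19 (not isolated)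
Conditions: TMSCH2MgCl (5 equiv), CeCl3 (5 equiv, dried), THF, −78 °C → rt; aq. NH4Cl; then SiO2, CH2Cl2, rt
Reagents that add atoms: (trimethylsilyl)methylmagnesium chloride, C[Si](C)(C)C[Mg]Cl
Why: Double 1,2-addition of the organocerium reagent to the methyl enoate (CeCl3 suppresses enolisation and conjugate addition, the neopentyl tert-butyl ester is too hindered and the β-carbon of the vinyl sulfone is neopentyl) followed by Peterson elimination on silica gel turns the ester carbon C8 into the 2-(silylmethyl)diene unit C7=C8(CH2SiMe3).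

Step 13
Reactants: 20 tert-butyl (S,6E)-7-[(E)-5-(tert-butyldiphenylsilyloxy)-3-methylpent-3-en-1-yl]-2,6-dimethyl-2-[(E)-2-(phenylsulfonyl)ethenyl]-8-[(trimethylsilyl)methyl]nona-6,8-dienoate
Product: 21 tert-butyl 6α-(phenylsulfonyl)-15-(tert-butyldiphenylsilyloxy)-17-(trimethylsilyl)labda-8,13E-dien-19-oate (trans-fused; 5α-H; 10β-CH3; 4β-CO2tBu)
Conditions: toluene (0.01 M), BHT (cat.), 140 °C, sealed tube, base-washed glass
Reagents that add atoms: none
Why: Thermal, concerted but asynchronous [4+2] cycloaddition of normal electron demand (type 1 intramolecular Diels–Alder reaction of a 1,7,9-decatriene): the diene C7=C8–C9=C10, made electron-rich by three alkyl groups and the allylic C–Si bond, adds suprafacially to the (E)-vinyl sulfone C5=C6, and the four-carbon tether C1–C4 fixes the regiochemistry (C6 to C7, C5 to C10) against the intermolecular preference. The closest known reactions are the cyclisations of 1-(arylsulfonyl)-1,7,9-decatrienes in hot toluene, the Diels–Alder reactions of 2-(trimethylsilylmethyl)buta-1,3-dienes, and the additions to dienes with an inside methyl group on a fully substituted terminus (2,6,6-trimethyl-1-vinylcyclohexene) that give the angular methyl group of drimanes. Ring B is closed as the cycloadduct ring by both new bonds, and ring A is closed by the C5–C10 bond alone as the fused (not bridged) tether ring, with a chair-like tether. C10 takes its configuration from the (E)-geometry of C9=C10 (tether outside, CH3 inside) and C5 from the transition state with the sulfonyl group endo and the tether exo, which together give the trans ring fusion (10-CH3 anti to 5-H) and a 6α-sulfone that step 14 removes; the absolute sense comes from C4, because in the chair-like tether the C4 substituent that is 1,3-syn to the inside methyl group of C10 should be the flat ester and not the methyl group, which puts CO2tBu axial (β) and C18 equatorial as the target needs. The step needs trans over cis fusion and one face of the dienophile: the first is secured by the endo preference of the (E)-sulfone and by the quaternary C4, which cannot lie under the diene, the second by the size difference between CH3 and CO2tBu at C4; the congested C5–C10 bond is the reason for the activating sulfone and the heat.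

Step 14
Reactants: 21 tert-butyl 6α-(phenylsulfonyl)-15-(tert-butyldiphenylsilyloxy)-17-(trimethylsilyl)labda-8,13E-dien-19-oate
Product: 22 tert-butyl 15-(tert-butyldiphenylsilyloxy)-17-(trimethylsilyl)labda-8,13E-dien-19-oate
Conditions: sodium amalgam (6% Na in Hg), Na2HPO4, MeOH/THF, −20 → 0 °C
Reagents that add atoms: none
Why: Reductive desulfonylation (electron transfer, C–S cleavage, protonation) removes the activating group and leaves C6 as CH2, while the ester, silyl ether and allylsilane are inert to the buffered conditions.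

Step 15
Reactants: 22 tert-butyl 15-(tert-butyldiphenylsilyloxy)-17-(trimethylsilyl)labda-8,13E-dien-19-oate
Product: 23 tert-butyl 15-(tert-butyldiphenylsilyloxy)labda-8(17),13E-dien-19-oate (9α-H)
Conditions: CF3CO2H (5 equiv), CH2Cl2, −40 → −20 °C, short time; aq. NaHCO3
Reagents that add atoms: none
Why: Protodesilylation of the allylsilane (SE2′): the proton adds to C9 axially from the α-face, anti to the 10β-methyl group, and the β-silyl cation at C8 loses silicon, which gives the exocyclic C8=C17 alkene and sets C9 with the side chain equatorial.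

Step 16
Reactants: 23 tert-butyl 15-(tert-butyldiphenylsilyloxy)labda-8(17),13E-dien-19-oate
Product: 25 tert-butyl 15-acetoxylabda-8(17),13E-dien-19-oate, via allylic alcohol 24 (not isolated)
Conditions: Bu4NF, THF, rt; then Et3N, Ac2O, DMAP (cat.), 0 °C → rt
Reagents that add atoms: acetic anhydride, CC(=O)OC(C)=O
Why: Fluoride cleavage of the silyl ether followed in the same flask by acyl transfer (DMAP-catalysed O-acetylation) to the primary allylic alcohol, with no acid present that could move the exocyclic alkene.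

Step 17
Reactants: 25 tert-butyl 15-acetoxylabda-8(17),13E-dien-19-oate
Product: 27 15-acetoxyisocupressic acid, via trimethylsilyl ester 26 (not isolated)
Conditions: TMSOTf, 2,6-lutidine, CH2Cl2, 0 °C; then pH 5 aqueous buffer, rt
Reagents that add atoms: none
Why: Silylation of the ester carbonyl and loss of the tert-butyl cation as isobutene (alkyl–oxygen cleavage, independent of the hindrance at C4) gives the silyl ester, which is hydrolysed on work-up, under non-protic buffered conditions that should spare the exocyclic alkene and the allylic acetate.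

## Compound list

1 | tert-butyl cyanoacetate | N#CCC(=O)OC(C)(C)C | starting material
2 | tert-butyl 2-cyanopropanoate (racemic) | CC(C#N)C(=O)OC(C)(C)C | intermediate
3 | tert-butyl (S)-2-cyano-2-methylpent-4-enoate | C=CC[C@@](C)(C#N)C(=O)OC(C)(C)C | intermediate
4 | tert-butyl (S)-2-{[(diisobutylalumanyl)imino]methyl}-2-methylpent-4-enoate (aluminated aldimine) | C=CC[C@@](C)(C=N[Al](CC(C)C)CC(C)C)C(=O)OC(C)(C)C | intermediate (not isolated)
5 | tert-butyl (S)-2-formyl-2-methylpent-4-enoate | C=CC[C@@](C)(C=O)C(=O)OC(C)(C)C | intermediate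
6 | tert-butyl (S)-2-methyl-2-[(E)-2-(phenylsulfonyl)ethenyl]pent-4-enoate | C=CC[C@@](C)(/C=C/S(=O)(=O)c1ccccc1)C(=O)OC(C)(C)C | intermediate
7 | tert-butyl(but-3-yn-1-yloxy)dimethylsilane | C#CCCO[Si](C)(C)C(C)(C)C | starting material
8 | [(E)-4-(tert-butyldimethylsilyloxy)-2-methylbut-1-en-1-yl]dimethylalane | C[Al](C)/C=C(\C)CCO[Si](C)(C)C(C)(C)C | intermediate (not isolated)
9 | lithium butyl[(E)-4-(tert-butyldimethylsilyloxy)-2-methylbut-1-en-1-yl]dimethylaluminate | [Li+].CCCC[Al-](C)(C)/C=C(\C)CCO[Si](C)(C)C(C)(C)C | intermediate (not isolated)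
10 | (E)-5-(tert-butyldimethylsilyloxy)-3-methylpent-2-en-1-ol | OC/C=C(\C)CCO[Si](C)(C)C(C)(C)C | intermediate
11 | (E)-5-(tert-butyldimethylsilyloxy)-1-(tert-butyldiphenylsilyloxy)-3-methylpent-2-ene | CC(C)(C)[Si](C)(C)OCC/C(C)=C/CO[Si](c1ccccc1)(c1ccccc1)C(C)(C)C | intermediate
12 | (E)-5-(tert-butyldiphenylsilyloxy)-3-methylpent-3-en-1-ol | OCC/C(C)=C/CO[Si](c1ccccc1)(c1ccccc1)C(C)(C)C | intermediate
13 | tert-butyl{[(E)-5-iodo-3-methylpent-2-en-1-yl]oxy}diphenylsilane | ICC/C(C)=C/CO[Si](c1ccccc1)(c1ccccc1)C(C)(C)C | intermediate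
14 | methyl acetoacetate | COC(=O)CC(C)=O | starting material
15 | methyl (E)-2-acetyl-7-(tert-butyldiphenylsilyloxy)-5-methylhept-5-enoate (racemic) | COC(=O)C(CC/C(C)=C/CO[Si](c1ccccc1)(c1ccccc1)C(C)(C)C)C(C)=O | intermediate
16 | methyl (E)-2-[(E)-5-(tert-butyldiphenylsilyloxy)-3-methylpent-3-en-1-yl]-3-(tosyloxy)but-2-enoate | COC(=O)/C(CC/C(C)=C/CO[Si](c1ccccc1)(c1ccccc1)C(C)(C)C)=C(\C)OS(=O)(=O)c1ccc(C)cc1 | intermediate
17 | tert-butyl (S)-5-(9-borabicyclo[3.3.1]nonan-9-yl)-2-methyl-2-[(E)-2-(phenylsulfonyl)ethenyl]pentanoate | B1(C2CCCC1CCC2)CCC[C@@](C)(/C=C/S(=O)(=O)c3ccccc3)C(=O)OC(C)(C)C | intermediate (not isolated)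
18 | 1-tert-butyl 8-methyl (S,6E)-7-[(E)-5-(tert-butyldiphenylsilyloxy)-3-methylpent-3-en-1-yl]-2,6-dimethyl-2-[(E)-2-(phenylsulfonyl)ethenyl]oct-6-enedioate | COC(=O)/C(CC/C(C)=C/CO[Si](c1ccccc1)(c1ccccc1)C(C)(C)C)=C(\C)CCC[C@@](C)(/C=C/S(=O)(=O)c1ccccc1)C(=O)OC(C)(C)C | intermediate
19 | tert-butyl (S,6E)-7-[(E)-5-(tert-butyldiphenylsilyloxy)-3-methylpent-3-en-1-yl]-8-hydroxy-2,6-dimethyl-2-[(E)-2-(phenylsulfonyl)ethenyl]-9-(trimethylsilyl)-8-[(trimethylsilyl)methyl]non-6-enoate | C[Si](C)(C)CC(O)(C[Si](C)(C)C)/C(CC/C(C)=C/CO[Si](c1ccccc1)(c1ccccc1)C(C)(C)C)=C(\C)CCC[C@@](C)(/C=C/S(=O)(=O)c1ccccc1)C(=O)OC(C)(C)C | intermediate (not isolated)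
20 | tert-butyl (S,6E)-7-[(E)-5-(tert-butyldiphenylsilyloxy)-3-methylpent-3-en-1-yl]-2,6-dimethyl-2-[(E)-2-(phenylsulfonyl)ethenyl]-8-[(trimethylsilyl)methyl]nona-6,8-dienoate | C=C(C[Si](C)(C)C)/C(CC/C(C)=C/CO[Si](c1ccccc1)(c1ccccc1)C(C)(C)C)=C(\C)CCC[C@@](C)(/C=C/S(=O)(=O)c1ccccc1)C(=O)OC(C)(C)C | intermediate
21 | tert-butyl 6α-(phenylsulfonyl)-15-(tert-butyldiphenylsilyloxy)-17-(trimethylsilyl)labda-8,13E-dien-19-oate (trans-fused; 5α-H; 10β-CH3; 4β-CO2tBu) | C[Si](C)(C)CC1=C(CC/C(C)=C/CO[Si](c2ccccc2)(c3ccccc3)C(C)(C)C)[C@@]4(C)CCC[C@](C)(C(=O)OC(C)(C)C)[C@@H]4[C@@H](S(=O)(=O)c5ccccc5)C1 | intermediate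
22 | tert-butyl 15-(tert-butyldiphenylsilyloxy)-17-(trimethylsilyl)labda-8,13E-dien-19-oate | C[Si](C)(C)CC1=C(CC/C(C)=C/CO[Si](c2ccccc2)(c3ccccc3)C(C)(C)C)[C@@]4(C)CCC[C@](C)(C(=O)OC(C)(C)C)[C@@H]4CC1 | intermediate
23 | tert-butyl 15-(tert-butyldiphenylsilyloxy)labda-8(17),13E-dien-19-oate (9α-H) | C=C1CC[C@@H]2[C@](C)(CCC[C@]2(C)C(=O)OC(C)(C)C)[C@H]1CC/C(C)=C/CO[Si](c3ccccc3)(c4ccccc4)C(C)(C)C | intermediate
24 | tert-butyl 15-hydroxylabda-8(17),13E-dien-19-oate (tert-butyl isocupressate) | C=C1CC[C@@H]2[C@](C)(CCC[C@]2(C)C(=O)OC(C)(C)C)[C@H]1CC/C(C)=C/CO | intermediate (not isolated)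
25 | tert-butyl 15-acetoxylabda-8(17),13E-dien-19-oate | C=C1CC[C@@H]2[C@](C)(CCC[C@]2(C)C(=O)OC(C)(C)C)[C@H]1CC/C(C)=C/COC(C)=O | intermediate
26 | trimethylsilyl 15-acetoxylabda-8(17),13E-dien-19-oate | C=C1CC[C@@H]2[C@](C)(CCC[C@]2(C)C(=O)O[Si](C)(C)C)[C@H]1CC/C(C)=C/COC(C)=O | intermediate (not isolated)
27 | 15-acetoxyisocupressic acid | C=C1CC[C@@H]2[C@](C)(CCC[C@]2(C)C(=O)O)[C@H]1CC/C(C)=C/COC(C)=O | target

## Step count and risks

Total step count: 17. Longest linear sequence: 13 steps (steps 5–17, from 7).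

Steps most likely to fail:

1. Step 13 (key step). The cycloaddition may be too slow, because the C5–C10 bond joins a neopentyl carbon to a fully substituted diene terminus. At the temperature then needed, a [1,5]-hydrogen shift from the inside methyl group or loss of the allylsilane may compete, and the face or fusion selectivity may erode. Fallback, from 18 back to 23, with a stronger donor diene that should react at lower temperature and a thermodynamic instead of a kinetic setting of C9: enoate 18 is methylenated at the methyl ester with Cp2Ti(μ-Cl)(μ-CH2)AlMe2 (toluene/THF/pyridine, −40 °C → rt; the neopentyl tert-butyl ester is left) to the 2-methoxy-1,3-diene F1. Its intramolecular Diels–Alder reaction (toluene, about 100 °C) should give the methyl enol ether adduct F2. Sodium amalgam with Na2HPO4 in MeOH removes the sulfone to give the enol ether F3. Aqueous oxalic acid in THF hydrolyses the enol ether and equilibrates C9 to the equatorial side chain, giving the 8-ketone F4. Wittig methylenation (Ph3P=CH2, THF, reflux) leads back to 23.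

2. Step 12. The organometallic reagent may consume the vinyl sulfone by conjugate addition or α-metalation before the hindered tetrasubstituted enoate has added twice. Fallback, from 5 back to 20, in which the sulfone is introduced only after the organocerium step: aldehyde 5 is reduced (NaBH4, MeOH, 0 °C) to the hydroxy ester F5. 9-BBN-H (2.2 equiv; the first equivalent is taken up by the hydroxyl group with loss of hydrogen) gives the bis-borylated adduct F6, which is coupled with 16 under the conditions of step 11 to the hydroxy enoate F7. TMSCH2MgCl/CeCl3 (one more equivalent for the alkoxide) gives the carbinol F8 and, on silica gel, the hydroxy triene F9. Dess–Martin oxidation (NaHCO3-buffered) to the aldehyde F10 and the Horner–Wadsworth–Emmons reaction of step 4 lead back to 20.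

3. Step 11. Transmetalation from boron to the hindered alkenylpalladium species may be slow, so that hydrolysis of the enol tosylate by the aqueous base takes over. Fallback, from 6 back to 18, with a preformed organozinc under anhydrous, base-free conditions (Negishi coupling): borane 17, made from 6 as in step 11, is oxidised with Me3NO (THF, 60 °C; no nucleophilic peroxide that could epoxidise the vinyl sulfone) to the alcohol F11. Iodination (I2, PPh3, imidazole) gives the iodide F12. Zinc insertion (Zn dust, LiCl, THF) gives the alkylzinc iodide F13, and coupling with 16 (Pd(OAc)2, SPhos, THF/NMP, 40 °C) leads back to 18.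

Further compounds
F1 | step 13 | tert-butyl (S,6E)-7-[(E)-5-(tert-butyldiphenylsilyloxy)-3-methylpent-3-en-1-yl]-8-methoxy-2,6-dimethyl-2-[(E)-2-(phenylsulfonyl)ethenyl]nona-6,8-dienoate | C=C(OC)/C(CC/C(C)=C/CO[Si](c1ccccc1)(c1ccccc1)C(C)(C)C)=C(\C)CCC[C@@](C)(/C=C/S(=O)(=O)c1ccccc1)C(=O)OC(C)(C)C
F2 | step 13 | tert-butyl 8-methoxy-6α-(phenylsulfonyl)-15-(tert-butyldiphenylsilyloxy)-17-norlabda-8,13E-dien-19-oate | COC1=C(CC/C(C)=C/CO[Si](c2ccccc2)(c3ccccc3)C(C)(C)C)[C@@]4(C)CCC[C@](C)(C(=O)OC(C)(C)C)[C@@H]4[C@@H](S(=O)(=O)c5ccccc5)C1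
F3 | step 13 | tert-butyl 8-methoxy-15-(tert-butyldiphenylsilyloxy)-17-norlabda-8,13E-dien-19-oate | COC1=C(CC/C(C)=C/CO[Si](c2ccccc2)(c3ccccc3)C(C)(C)C)[C@@]4(C)CCC[C@](C)(C(=O)OC(C)(C)C)[C@@H]4CC1
F4 | step 13 | tert-butyl 8-oxo-15-(tert-butyldiphenylsilyloxy)-17-norlabd-13E-en-19-oate (9α-H) | O=C1CC[C@@H]2[C@](C)(CCC[C@]2(C)C(=O)OC(C)(C)C)[C@H]1CC/C(C)=C/CO[Si](c3ccccc3)(c4ccccc4)C(C)(C)C
F5 | step 12 | tert-butyl (S)-2-(hydroxymethyl)-2-methylpent-4-enoate | C=CC[C@@](C)(CO)C(=O)OC(C)(C)C
F6 | step 12 | tert-butyl (S)-5-(9-borabicyclo[3.3.1]nonan-9-yl)-2-[(9-borabicyclo[3.3.1]nonan-9-yloxy)methyl]-2-methylpentanoate | B1(C2CCCC1CCC2)CCC[C@@](C)(COB3C4CCCC3CCC4)C(=O)OC(C)(C)C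
F7 | step 12 | 1-tert-butyl 8-methyl (S,6E)-7-[(E)-5-(tert-butyldiphenylsilyloxy)-3-methylpent-3-en-1-yl]-2-(hydroxymethyl)-2,6-dimethyloct-6-enedioate | COC(=O)/C(CC/C(C)=C/CO[Si](c1ccccc1)(c1ccccc1)C(C)(C)C)=C(\C)CCC[C@@](C)(CO)C(=O)OC(C)(C)C
F8 | step 12 | tert-butyl (S,6E)-7-[(E)-5-(tert-butyldiphenylsilyloxy)-3-methylpent-3-en-1-yl]-8-hydroxy-2-(hydroxymethyl)-2,6-dimethyl-9-(trimethylsilyl)-8-[(trimethylsilyl)methyl]non-6-enoate | C[Si](C)(C)CC(O)(C[Si](C)(C)C)/C(CC/C(C)=C/CO[Si](c1ccccc1)(c1ccccc1)C(C)(C)C)=C(\C)CCC[C@@](C)(CO)C(=O)OC(C)(C)C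
F9 | step 12 | tert-butyl (S,6E)-7-[(E)-5-(tert-butyldiphenylsilyloxy)-3-methylpent-3-en-1-yl]-2-(hydroxymethyl)-2,6-dimethyl-8-[(trimethylsilyl)methyl]nona-6,8-dienoate | C=C(C[Si](C)(C)C)/C(CC/C(C)=C/CO[Si](c1ccccc1)(c1ccccc1)C(C)(C)C)=C(\C)CCC[C@@](C)(CO)C(=O)OC(C)(C)C
F10 | step 12 | tert-butyl (S,6E)-7-[(E)-5-(tert-butyldiphenylsilyloxy)-3-methylpent-3-en-1-yl]-2-formyl-2,6-dimethyl-8-[(trimethylsilyl)methyl]nona-6,8-dienoate | C=C(C[Si](C)(C)C)/C(CC/C(C)=C/CO[Si](c1ccccc1)(c1ccccc1)C(C)(C)C)=C(\C)CCC[C@@](C)(C=O)C(=O)OC(C)(C)C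
F11 | step 11 | tert-butyl (S)-5-hydroxy-2-methyl-2-[(E)-2-(phenylsulfonyl)ethenyl]pentanoate | OCCC[C@@](C)(/C=C/S(=O)(=O)c1ccccc1)C(=O)OC(C)(C)C
F12 | step 11 | tert-butyl (S)-5-iodo-2-methyl-2-[(E)-2-(phenylsulfonyl)ethenyl]pentanoate | ICCC[C@@](C)(/C=C/S(=O)(=O)c1ccccc1)C(=O)OC(C)(C)C
F13 | step 11 | {(S)-5-tert-butoxy-4-methyl-5-oxo-4-[(E)-2-(phenylsulfonyl)ethenyl]pentyl}zinc iodide | I[Zn]CCC[C@@](C)(/C=C/S(=O)(=O)c1ccccc1)C(=O)OC(C)(C)C
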